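The earlier runs and the new flask stem from a simulated flask for an exercise.

A small charge of free enzyme, 2.0 µM against 0.020 M of substrate at 5 °C, gives target in shrinking gains, up to 60.6 % by 40.0 h.

- beta: substrate 0.020 M; free enzyme 2 µM; temperature 5 °C; the very flask that is asked about, followed so far
- flask: substrate 0.020 M; free enzyme 2.0 µM; temperature 5 °C; time 2.0 d

beta run (percent of the substrate charged)

| time / h | target / % |
|---|---|
| 2.50 | 22.7 |
| 8.00 | 42.7 |
| 15.0 | 51.9 |
| 20.0 | 55.5 |
| 30.0 | 59.3 |
| 40.0 | 60.6 |

(scatter of a reading: 0.3 percentage points)

- target, in percent of the substrate first charged, at 2.0 d
- what to do for the largest gain in target; "none" if nothing gains more than 2 percentage points (Thursday's / Saturday's / Friday's / Monday's / none)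
- target present, with what was taken out counted in, in percent of the substrate first charged, after Thursday's
- target present, with what was taken out counted in, in percent of the substrate first charged, after Saturday's

- Thursday's: change nothing and wait 25 h more
- Saturday's: at 2.0 d take out 90 % of the target then present, then wait 25 h
- Friday's: at 2.0 d raise the temperature by 25 K, then wait 25 h
- Monday's: at 2.0 d add free enzyme, 100 % of the amount charged, then wait 25 h

- target taken out counts as made
- additions bring no volume worth counting
- the earlier runs do not show what temperature does; that part of a forecast is a guess

Two chemists stand at the board. Both start from the last two ten-hour gains: 3.8 percentage points up to 30.0 h, then 1.3 points up to 40.0 h, which is smaller. From these they read 9.32 h as the time in which the gain per hour falls by a factor e, the fade time, a reading that carries the scatter of 0.3 points.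

The first says this flask is relaxing to balance, so taking out target restarts it and more enzyme does nothing. The second says the enzyme is dying, so the fade time measures its working life, and taking out target does nothing. This is thermodynamic against kinetic control of the plateau.

The second view brings a rule. The enzyme's dose up to a given time is its charge times the fade time times one minus exp(−time/fade time). A flask with less enzyme should then match this flask at the hour of equal dose. On this view a fresh charge on Monday's plan gives, in 25 h, nearly all of the first charge's dose over 2.0 d. If the rate also falls as substrate falls, the fade time belongs to enzyme and substrate together, not to the enzyme by itself.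

My own reckoning extends the shrinking gains to a level near 61.3 %, a reading with the same scatter, and either view gives such a level, so this run does not part them.

The forecast takes the first side, in its words: “I favour equilibrium, with K about 1.6.” It gives 61.3 % now, 61.7 % after Thursday's and 81.5 % after Saturday's, and it chooses Saturday's.

The flask gives 61.5 %, and the best step is Monday's.

    free enzyme → spent catalyst (k = 8.40 × 10⁻⁴ min⁻¹, Ea = 93.0 kJ mol⁻¹)
    free enzyme → unfolded enzyme (k = 7.20 × 10⁻⁵ min⁻¹, Ea = 187 kJ mol⁻¹)
    substrate + free enzyme → target + free enzyme, rate k3*[substrate]^3*[free enzyme]/(1 + ([substrate]/Kh3)^3) (29.0 mM, k = 63000 M⁻³ s⁻¹, Ea = 23.0 kJ mol⁻¹)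
    (constants at 5 °C)

Monday's gains 9.6 points, whereas Saturday's gains 0.96 points, the same as waiting, so both end at 62.5 %. At 48.0 h free enzyme stands at 7.23 % of its charge with 38.5 % of the substrate still there. The first chemist keeps the flask left as it is, which looks like balance: 61.5 % becomes 62.8 % at 480 h. With a quarter of the enzyme, 5.0 × 10⁻⁷ M, the fade time puts the hour of equal dose at 2.66 h. That neighbour ends at 34.3 %, the target this flask held at 4.80 h, which is later than that hour.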